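**Plan**

1. Numbering: guaianolide half C1–C15, seco-eudesmanolide half C1′–C15′. Retrosynthesis: (a) C2–OAc from a C2 carboxylic acid; (b) cut C1–C13′ and C2–C3, the two bonds that close the cyclopentane C1–C2–C3–C11′–C13′ of the bicyclo[2.2.1]heptene; (c) cut C4–C5; (d) cut C3–C11′ and C3=C4.
2. Forward: fragment 1 (seven-membered ring, trans-lactone, exocyclic C1=C2 enoate, C5 boronate) by alkylation, ring-closing metathesis and olefination; fragment 2 (cyclohexene cis-lactone, quaternary C11′ carrying CH2I and a (Z)-2-iodopropenyl arm) by carbene ring expansion, Negishi coupling, iodo-aldol and Wittig reaction.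
3. Suzuki coupling joins C4–C5; one tin hydride radical cascade then closes the six-membered ring (C13′ to C1) and the one-carbon bridge (C2 to C3) and leaves C4=C5; methylenation, decarboxylative acetoxylation and acetylation finish.
4. What makes the event possible: the CH2I group on spiro C11′ gives a primary radical that cannot eliminate, C1 is the β-carbon of an exocyclic enoate, and C3 is the terminus of a C3=C4–C5=C6 diene held 1,4 across the ring made by the first closure.
5. Stereochemistry: C7/C8 from (S)-5-(hydroxymethyl)furan-2(5H)-one, C10 by Evans alkylation, C7′/C8′ from (1S,5R)-2-oxabicyclo[3.3.0]oct-6-en-3-one, C4′ from (S)-γ-valerolactone, C10′ and C11′ by convex-face additions, C1 anti to the C10 methyl, C3 by the bicycle, C2 by acetate capture of the 7-norbornenyl cation anti to C4=C5.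

Key step: step 25

Assumption: the drawn enantiomer is the goal as such, so no natural sesquiterpene lactone is used as starting material; the exocyclic enoate of 12, 13 and 32 is carried as an E/Z mixture because both isomers give the same radical.

**Fragment 1**

Step 1
Reactants: 1 (S)-5-(hydroxymethyl)furan-2(5H)-one
Product: 2 (S)-5-[(tert-butyldiphenylsilyloxy)methyl]furan-2(5H)-one
Conditions: TBDPSCl, imidazole, DMF, 0 °C to rt
Reagents that add atoms: tert-butyl(chloro)diphenylsilane, CC(C)(C)[Si](Cl)(c1ccccc1)c1ccccc1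
Why: Silylation of the primary alcohol should proceed without touching the C8 stereocentre.

Step 2
Reactants: 2 (S)-5-[(tert-butyldiphenylsilyloxy)methyl]furan-2(5H)-one
Product: 3 (4R,5S)-5-[(tert-butyldiphenylsilyloxy)methyl]-4-vinyldihydrofuran-2(3H)-one
Conditions: vinylMgBr, CuI (cat.), THF, −78 °C; NH4Cl aq
Reagents that add atoms: vinylmagnesium bromide, C=C[Mg]Br
Why: Copper-catalysed conjugate addition to the butenolide should occur anti to the C5 substituent and so set C7 trans to C8.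

Step 3
Reactants: 3 (4R,5S)-5-[(tert-butyldiphenylsilyloxy)methyl]-4-vinyldihydrofuran-2(3H)-one
Product: 4 (4R,5S)-5-(hydroxymethyl)-4-vinyldihydrofuran-2(3H)-one
Conditions: TBAF, AcOH, THF, 0 °C
Reagents that add atoms: none
Why: Buffered fluoride desilylation should free the primary alcohol without opening the lactone.

Step 4
Reactants: 4 (4R,5S)-5-(hydroxymethyl)-4-vinyldihydrofuran-2(3H)-one
Product: 5 [(2S,3R)-5-oxo-3-vinyltetrahydrofuran-2-yl]methyl triflate
Conditions: Tf2O, pyridine, CH2Cl2, −78 °C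
Reagents that add atoms: trifluoromethanesulfonic anhydride, O=S(=O)(OS(=O)(=O)C(F)(F)F)C(F)(F)F
Why: Triflation turns the primary alcohol into an electrophile reactive enough for an imide enolate at low temperature.

Step 5
Reactants: 5 [(2S,3R)-5-oxo-3-vinyltetrahydrofuran-2-yl]methyl triflate; 6 (S)-4-benzyl-3-propionyloxazolidin-2-one
Product: 7 (S)-4-benzyl-3-{(R)-2-methyl-3-[(2R,3R)-5-oxo-3-vinyltetrahydrofuran-2-yl]propanoyl}oxazolidin-2-one
Conditions: 6, NaHMDS, THF, −78 °C; then 5, −78 to −40 °C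
Reagents that add atoms: none
Why: Evans alkylation of the Z-enolate on the face away from the benzyl group should set the C10 methyl centre as R, and the imide enolate is too weakly basic to deprotonate the lactone.

Step 6
Reactants: 7 (S)-4-benzyl-3-{(R)-2-methyl-3-[(2R,3R)-5-oxo-3-vinyltetrahydrofuran-2-yl]propanoyl}oxazolidin-2-one
Product: 8 S-ethyl (R)-2-methyl-3-[(2R,3R)-5-oxo-3-vinyltetrahydrofuran-2-yl]propanethioate
Conditions: EtSH, n-BuLi, THF, 0 °C
Reagents that add atoms: ethanethiol, CCS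
Why: Thiolate transacylation removes the auxiliary at the exocyclic imide carbonyl without epimerising the α-centre.

Step 7
Reactants: 8 S-ethyl (R)-2-methyl-3-[(2R,3R)-5-oxo-3-vinyltetrahydrofuran-2-yl]propanethioate
Product: 9 (4R,5R)-5-[(R)-2-methyl-3-oxopent-4-en-1-yl]-4-vinyldihydrofuran-2(3H)-one
Conditions: CH2=CHSnBu3, Pd2(dba)3, tri(2-furyl)phosphine, CuO2PPh2, THF, 50 °C
Reagents that add atoms: tributyl(vinyl)stannane, C=C[Sn](CCCC)(CCCC)CCCC
Why: Liebeskind–Srogl-type thioester–stannane coupling gives the vinyl ketone under neutral conditions that spare the lactone and the α-stereocentre.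

Step 8
Reactants: 9 (4R,5R)-5-[(R)-2-methyl-3-oxopent-4-en-1-yl]-4-vinyldihydrofuran-2(3H)-one
Product: 10 (3aR,7R,8aR)-7-methyl-3,3a,8,8a-tetrahydro-2H-cyclohepta[b]furan-2,6(7H)-dione
Conditions: second-generation Grubbs catalyst, CH2Cl2 (2 mM), 40 °C
Reagents that add atoms: none
Why: Ring-closing metathesis of the vinyl ketone with the C7 vinyl group should close the cycloheptenone (C5=C6) with loss of ethene.

Step 9
Reactants: 10 (3aR,7R,8aR)-7-methyl-3,3a,8,8a-tetrahydro-2H-cyclohepta[b]furan-2,6(7H)-dione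
Product: 11 (3aR,7R,8aR)-5-iodo-7-methyl-3,3a,8,8a-tetrahydro-2H-cyclohepta[b]furan-2,6(7H)-dione
Conditions: I2, pyridine, CH2Cl2, rt
Reagents that add atoms: iodine, II
Why: α-Iodination of the enone by pyridine addition, iodination and elimination places the halogen on C5.

Step 10
Reactants: 11 (3aR,7R,8aR)-5-iodo-7-methyl-3,3a,8,8a-tetrahydro-2H-cyclohepta[b]furan-2,6(7H)-dione
Product: 12 tert-butyl 2-[(3aR,7R,8aR)-5-iodo-7-methyl-2-oxo-3,3a,8,8a-tetrahydro-2H-cyclohepta[b]furan-6(7H)-ylidene]acetate (E/Z mixture)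
Conditions: t-BuO2CCH2SiMe3, LDA, THF, −78 °C; then 11, −78 to 0 °C
Reagents that add atoms: tert-butyl (trimethylsilyl)acetate, CC(C)(C)OC(=O)C[Si](C)(C)C
Why: Peterson olefination adds the small α-silyl ester enolate 1,2 to the hindered ketone and eliminates silanolate, giving the C1=C2 enoate without a regiochemical choice.

Step 11
Reactants: 12 tert-butyl 2-[(3aR,7R,8aR)-5-iodo-7-methyl-2-oxo-3,3a,8,8a-tetrahydro-2H-cyclohepta[b]furan-6(7H)-ylidene]acetate
Product: 13 tert-butyl 2-[(3aR,7R,8aR)-7-methyl-2-oxo-5-(4,4,5,5-tetramethyl-1,3,2-dioxaborolan-2-yl)-3,3a,8,8a-tetrahydro-2H-cyclohepta[b]furan-6(7H)-ylidene]acetate (fragment 1)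
Conditions: B2pin2, PdCl2(dppf), KOAc, dioxane, 80 °C
Reagents that add atoms: bis(pinacolato)diboron, CC1(C)OB(OC1(C)C)B1OC(C)(C)C(C)(C)O1
Why: Miyaura borylation turns the C5 alkenyl iodide into the nucleophilic partner for the fragment union.

**Fragment 2**

Step 12
Reactants: 14 (1S,5R)-2-oxabicyclo[3.3.0]oct-6-en-3-one
Product: 15 exo-6,6-dibromocyclopropane adduct of 14 (tricyclic cis-lactone)
Conditions: PhHgCBr3, benzene, 80 °C
Reagents that add atoms: phenyl(tribromomethyl)mercury, BrC(Br)(Br)[Hg]c1ccccc1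
Why: Neutral thermal transfer of dibromocarbene to the cyclopentene should occur on the convex face and supplies the future C5′.

Step 13
Reactants: 15 exo-6,6-dibromocyclopropane adduct of 14
Product: 16 (3aR,7aS)-5-bromo-6-hydroxy-3a,6,7,7a-tetrahydrobenzofuran-2(3H)-one (C6 epimers)
Conditions: AgNO3, acetone/H2O, 55 °C
Reagents that add atoms: water, O
Why: Silver-assisted disrotatory opening of the gem-dibromocyclopropane gives a 2-bromoallyl cation that water should capture at the terminus remote from the ring-fusion carbon, expanding the ring to the cyclohexene.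

Step 14
Reactants: 16 (3aR,7aS)-5-bromo-6-hydroxy-3a,6,7,7a-tetrahydrobenzofuran-2(3H)-one
Product: 17 (3aR,7aS)-5-bromo-3a,7a-dihydrobenzofuran-2,6(3H,7H)-dione
Conditions: Dess–Martin periodinane, CH2Cl2, rt
Reagents that add atoms: none
Why: Neutral oxidation of the allylic alcohol gives the α-bromoenone without β-elimination of the lactone oxygen.

Step 15
Reactants: 18 (S)-γ-valerolactone
Product: 19 (S)-pentane-1,4-diol
Conditions: LiAlH4, THF, 0 °C to rt
Reagents that add atoms: none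
Why: Hydride reduction of the lactone leaves the carbinol stereocentre untouched.

Step 16
Reactants: 19 (S)-pentane-1,4-diol
Product: 20 (S)-5-(tert-butyldiphenylsilyloxy)pentan-2-ol
Conditions: TBDPSCl, imidazole, CH2Cl2, −20 °C
Reagents that add atoms: tert-butyl(chloro)diphenylsilane, CC(C)(C)[Si](Cl)(c1ccccc1)c1ccccc1
Why: The bulky silyl chloride should select the primary hydroxyl.

Step 17
Reactants: 20 (S)-5-(tert-butyldiphenylsilyloxy)pentan-2-ol
Product: 21 (R)-tert-butyl[(4-iodopentyl)oxy]diphenylsilane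
Conditions: I2, PPh3, imidazole, CH2Cl2, 0 °C
Reagents that add atoms: iodine, II
Why: The Appel reaction replaces the secondary hydroxyl by iodide with inversion.

Step 18
Reactants: 17 (3aR,7aS)-5-bromo-3a,7a-dihydrobenzofuran-2,6(3H,7H)-dione; 21 (R)-tert-butyl[(4-iodopentyl)oxy]diphenylsilane
Product: 24 (3aR,7aS)-5-[(R)-5-(tert-butyldiphenylsilyloxy)pentan-2-yl]-3a,7a-dihydrobenzofuran-2,6(3H,7H)-dione, via alkyllithium 22 (not isolated), via alkylzinc 23 (not isolated)
Conditions: 21, t-BuLi, pentane/Et2O, −100 °C; Me3SiCH2ZnBr·LiBr, THF, −100 to −50 °C; then 17, Pd2(dba)3, SPhos, THF, −25 °C to rt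
Reagents that add atoms: none
Why: Iodine–lithium exchange at −100 °C and transmetalation to zinc proceed with retention, and stereoretentive Negishi coupling of the configurationally stable secondary alkylzinc with the α-bromoenone carries the C4′ centre onto C5′.

Step 19
Reactants: 24 (3aR,7aS)-5-[(R)-5-(tert-butyldiphenylsilyloxy)pentan-2-yl]-3a,7a-dihydrobenzofuran-2,6(3H,7H)-dione
Product: 25 (3aR,6R,7aS)-5-[(R)-5-(tert-butyldiphenylsilyloxy)pentan-2-yl]-6-hydroxy-6-methyl-3a,6,7,7a-tetrahydrobenzofuran-2(3H)-one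
Conditions: MeMgBr, CeCl3, THF, −78 °C
Reagents that add atoms: methylmagnesium bromide, C[Mg]Br
Why: Organocerium 1,2-addition to the enone from the convex face of the cis-fused bicycle should place the methyl group syn to the ring-fusion hydrogens and the C10′ hydroxyl on the lactone side.

Step 20
Reactants: 25 (3aR,6R,7aS)-5-[(R)-5-(tert-butyldiphenylsilyloxy)pentan-2-yl]-6-hydroxy-6-methyl-3a,6,7,7a-tetrahydrobenzofuran-2(3H)-one
Product: 28 (3aS,6R,7aS)-5-[(R)-5-(tert-butyldiphenylsilyloxy)pentan-2-yl]-6-hydroxy-6-methyl-3-methylene-3a,6,7,7a-tetrahydrobenzofuran-2(3H)-one, via Mannich base 26 (not isolated), via methiodide 27 (not isolated)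
Conditions: LiHMDS, THF, −78 °C; CH2=NMe2 I; then MeI, MeOH; then NaHCO3, CH2Cl2/H2O
Reagents that add atoms: Eschenmoser's salt, C=[N+](C)C.[I-]
Why: Mannich reaction of the lactone enolate followed by quaternisation and elimination is the standard route to the α-methylene lactone and supplies C13′.

Step 21
Reactants: 28 (3aS,6R,7aS)-5-[(R)-5-(tert-butyldiphenylsilyloxy)pentan-2-yl]-6-hydroxy-6-methyl-3-methylene-3a,6,7,7a-tetrahydrobenzofuran-2(3H)-one
Product: 29 (3S,3aS,6R,7aS)-3-(hydroxymethyl)-3-(iodomethyl) lactone (CH2I on the concave face, CH2OH on the convex face)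
Conditions: Et2AlI, CH2Cl2, −78 °C; CH2O (gas), −78 to −30 °C
Reagents that add atoms: diethylaluminium iodide, CC[Al](I)CC; formaldehyde, C=O
Why: In this iodo-aldol (halo-Michael/aldol) reaction iodide adds to C13′ and the aluminium enolate is hydroxymethylated at C11′ on its convex face, anti to the fused cyclohexene, which sets the quaternary centre and brings in C3.

Step 22
Reactants: 29 3-(hydroxymethyl)-3-(iodomethyl) lactone
Product: 30 3-formyl-3-(iodomethyl) lactone
Conditions: Dess–Martin periodinane, CH2Cl2, 0 °C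
Reagents that add atoms: none
Why: Neutral oxidation gives the non-enolisable neopentyl aldehyde without retro-aldol loss of formaldehyde.

Step 23
Reactants: 30 3-formyl-3-(iodomethyl) lactone
Product: 31 3-(iodomethyl)-3-[(Z)-2-iodoprop-1-enyl] lactone (fragment 2)
Conditions: [Ph3PCH(I)CH3]I, NaHMDS, THF, −78 °C; then 30
Reagents that add atoms: (1-iodoethyl)triphenylphosphonium iodide, CC(I)[P+](c1ccccc1)(c1ccccc1)c1ccccc1.[I-]
Why: Stork–Zhao olefination with the α-iodo ylide is kinetically cis-selective and should place iodine cis to C11′, which is the (Z)-geometry of C3=C4 that the later six-membered ring requires.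

**Union and endgame**

Step 24
Reactants: 13 fragment 1 boronate; 31 fragment 2 vinyl iodide
Product: 32 cascade precursor (C4–C5 linked trienoate with neopentyl iodide)
Conditions: PdCl2(dppf), Ph3As, Cs2CO3, DMF/THF/H2O, rt
Reagents that add atoms: none
Why: Suzuki–Miyaura coupling joins C4 and C5 with retention of both alkene geometries, and the neopentyl carbon–iodine bond is inert to zerovalent palladium.

Step 25
Reactants: 32 cascade precursor
Product: 36 pentacyclic tert-butyl ester (C2 epimers), via primary radical 33 (not isolated), via ester radical 34 (not isolated), via allyl radical 35 (not isolated)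
Conditions: Bu3SnH (syringe pump), AIBN, benzene (2 mM), 80 °C
Reagents that add atoms: none
Why: Tributyltin radical abstracts iodine from C13′, and the primary radical, which has no β-hydrogen because C11′ is already quaternary, adds 6-exo-trig to C1, the β-carbon of the exocyclic enoate, rather than 5-exo to C5, because this mode is polarity-matched, gives a stabilised α-ester radical and keeps the C3=C4–C5=C6 diene conjugated. The electrophilic C2 radical then closes the bridge by a transannular 5-exo-trig addition to C3, the terminus of the electron-rich diene that lies 1,4 across the new cyclohexene, and the C4–C5–C6 allyl radical should take hydrogen from Bu3SnH at its less hindered secondary end C6, which leaves the tetrasubstituted C4=C5 bond. The closest known reaction type is the tin hydride tandem radical cyclisation in which a conjugate 6-exo closure is followed by 5-exo closure of a cyclohexenylmethyl radical to a norbornyl skeleton. C1 is set by attack anti to the adjacent C10 methyl group, C3 is fixed by the geometry of the bicycle once C1 and C11′ are given, and the C2 epimer ratio is irrelevant because C2 is levelled in step 28. The step needs high dilution and slow hydride addition so that both closures outrun reduction, and it relies on the (Z)-geometry of C3=C4 from step 23.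

Step 26
Reactants: 36 pentacyclic tert-butyl ester
Product: 39 pentacyclic tert-butyl ester with C11=C13 methylene lactone, via Mannich base 37 (not isolated), via methiodide 38 (not isolated)
Conditions: LiHMDS, THF, −78 °C; CH2=NMe2 I; then MeI, MeOH; then NaHCO3, CH2Cl2/H2O
Reagents that add atoms: Eschenmoser's salt, C=[N+](C)C.[I-]
Why: Only the trans-lactone has accessible α-hydrogens (C11′ is quaternary and the C2 ester hydrogen is buried), so the Mannich–elimination sequence should methylenate C11 alone, before any acetate is present.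

Step 27
Reactants: 39 pentacyclic tert-butyl ester with methylene lactone
Product: 41 C2 carboxylic acid with C10′ trimethylsilyl ether, via bis-silyl derivative 40 (not isolated)
Conditions: TMSOTf, 2,6-lutidine, CH2Cl2, 0 °C; pH 7 buffer
Reagents that add atoms: trimethylsilyl triflate, C[Si](C)(C)OS(=O)(=O)C(F)(F)F
Why: Silyl triflate cleaves the tert-butyl ester through its silyl ester under buffered non-protic conditions and at the same time masks the tertiary allylic alcohol for the oxidation that follows.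

Step 28
Reactants: 41 C2 carboxylic acid with C10′ trimethylsilyl ether
Product: 42 C2 acetate (anti to C4=C5) with C10′ trimethylsilyl ether and C1′ silyl ether
Conditions: Pb(OAc)4, Cu(OAc)2 (cat.), pyridine, benzene, 80 °C
Reagents that add atoms: lead tetraacetate, CC(=O)O[Pb](OC(C)=O)(OC(C)=O)OC(C)=O
Why: In this Kochi oxidative decarboxylation the C2 radical is oxidised to the 7-norbornenyl cation, which the C4=C5 π bond stabilises and acetate captures anti to that bond, so both C2 epimers should converge on the required (R)-acetate.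

Step 29
Reactants: 42 C2 acetate with two silyl ethers
Product: 43 C1′,C10′-diol C2-acetate
Conditions: HF·pyridine, THF, 0 °C to rt
Reagents that add atoms: none
Why: Fluoride-mediated desilylation removes both silyl ethers without touching the acetate or the two lactones.

Step 30
Reactants: 43 C1′,C10′-diol C2-acetate
Product: 44 target CNP0257312.1
Conditions: Ac2O, pyridine, CH2Cl2, 0 °C
Reagents that add atoms: acetic anhydride, CC(=O)OC(C)=O
Why: Acetylation should take the primary C1′ hydroxyl only, because the tertiary allylic C10′ hydroxyl is inert under these conditions.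

**Compound list**

1 | (S)-5-(hydroxymethyl)furan-2(5H)-one | O=C1C=C[C@@H](CO)O1 | starting material
2 | (S)-5-[(tert-butyldiphenylsilyloxy)methyl]furan-2(5H)-one | O=C1C=C[C@@H](CO[Si](c2ccccc2)(c2ccccc2)C(C)(C)C)O1 | intermediate
3 | (4R,5S)-5-[(tert-butyldiphenylsilyloxy)methyl]-4-vinyldihydrofuran-2(3H)-one | C1C(=O)O[C@H](CO[Si](c2ccccc2)(c2ccccc2)C(C)(C)C)[C@H]1C=C | intermediate
4 | (4R,5S)-5-(hydroxymethyl)-4-vinyldihydrofuran-2(3H)-one | C1C(=O)O[C@H](CO)[C@H]1C=C | intermediate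
5 | [(2S,3R)-5-oxo-3-vinyltetrahydrofuran-2-yl]methyl triflate | C1C(=O)O[C@H](COS(=O)(=O)C(F)(F)F)[C@H]1C=C | intermediate
6 | (S)-4-benzyl-3-propionyloxazolidin-2-one | CCC(=O)N1C(=O)OC[C@@H]1Cc1ccccc1 | starting material
7 | (S)-4-benzyl-3-{(R)-2-methyl-3-[(2R,3R)-5-oxo-3-vinyltetrahydrofuran-2-yl]propanoyl}oxazolidin-2-one | C1C(=O)O[C@H](C[C@@H](C)C(=O)N2C(=O)OC[C@@H]2Cc2ccccc2)[C@H]1C=C | intermediate
8 | S-ethyl (R)-2-methyl-3-[(2R,3R)-5-oxo-3-vinyltetrahydrofuran-2-yl]propanethioate | C1C(=O)O[C@H](C[C@@H](C)C(=O)SCC)[C@H]1C=C | intermediate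
9 | (4R,5R)-5-[(R)-2-methyl-3-oxopent-4-en-1-yl]-4-vinyldihydrofuran-2(3H)-one | C1C(=O)O[C@H](C[C@@H](C)C(=O)C=C)[C@H]1C=C | intermediate
10 | (3aR,7R,8aR)-7-methyl-3,3a,8,8a-tetrahydro-2H-cyclohepta[b]furan-2,6(7H)-dione | C1C(=O)O[C@@H]2C[C@@H](C)C(=O)C=C[C@@H]12 | intermediate
11 | (3aR,7R,8aR)-5-iodo-7-methyl-3,3a,8,8a-tetrahydro-2H-cyclohepta[b]furan-2,6(7H)-dione | C1C(=O)O[C@@H]2C[C@@H](C)C(=O)C(I)=C[C@@H]12 | intermediate
12 | tert-butyl 2-[(3aR,7R,8aR)-5-iodo-7-methyl-2-oxo-3,3a,8,8a-tetrahydro-2H-cyclohepta[b]furan-6(7H)-ylidene]acetate (E/Z mixture) | C1C(=O)O[C@@H]2C[C@@H](C)C(=CC(=O)OC(C)(C)C)C(I)=C[C@@H]12 | intermediate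
13 | fragment 1: 5-(pinacolboryl) analogue of 12 | C1C(=O)O[C@@H]2C[C@@H](C)C(=CC(=O)OC(C)(C)C)C(B3OC(C)(C)C(C)(C)O3)=C[C@@H]12 | intermediate
14 | (1S,5R)-2-oxabicyclo[3.3.0]oct-6-en-3-one | O=C1C[C@@H]2C=CC[C@@H]2O1 | starting material
15 | exo-6,6-dibromocyclopropane adduct of 14 | O=C1C[C@@H]2[C@@H]3[C@@H](C3(Br)Br)C[C@@H]2O1 | intermediate
16 | (3aR,7aS)-5-bromo-6-hydroxy-3a,6,7,7a-tetrahydrobenzofuran-2(3H)-one (C6 epimers) | O=C1C[C@@H]2C=C(Br)C(O)C[C@@H]2O1 | intermediate
17 | (3aR,7aS)-5-bromo-3a,7a-dihydrobenzofuran-2,6(3H,7H)-dione | O=C1C[C@@H]2C=C(Br)C(=O)C[C@@H]2O1 | intermediate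
18 | (S)-γ-valerolactone | C[C@H]1CCC(=O)O1 | starting material
19 | (S)-pentane-1,4-diol | C[C@H](O)CCCO | intermediate
20 | (S)-5-(tert-butyldiphenylsilyloxy)pentan-2-ol | C[C@H](O)CCCO[Si](c1ccccc1)(c1ccccc1)C(C)(C)C | intermediate
21 | (R)-tert-butyl[(4-iodopentyl)oxy]diphenylsilane | C[C@@H](I)CCCO[Si](c1ccccc1)(c1ccccc1)C(C)(C)C | intermediate
22 | (R)-[5-(tert-butyldiphenylsilyloxy)pentan-2-yl]lithium | C[C@@H]([Li])CCCO[Si](c1ccccc1)(c1ccccc1)C(C)(C)C | intermediate
23 | (R)-[5-(tert-butyldiphenylsilyloxy)pentan-2-yl][(trimethylsilyl)methyl]zinc | C[C@@H]([Zn]C[Si](C)(C)C)CCCO[Si](c1ccccc1)(c1ccccc1)C(C)(C)C | intermediate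
24 | (3aR,7aS)-5-[(R)-5-(tert-butyldiphenylsilyloxy)pentan-2-yl]-3a,7a-dihydrobenzofuran-2,6(3H,7H)-dione | O=C1C[C@@H]2C=C([C@H](C)CCCO[Si](c3ccccc3)(c3ccccc3)C(C)(C)C)C(=O)C[C@@H]2O1 | intermediate
25 | (3aR,6R,7aS)-5-[(R)-5-(tert-butyldiphenylsilyloxy)pentan-2-yl]-6-hydroxy-6-methyl-3a,6,7,7a-tetrahydrobenzofuran-2(3H)-one | O=C1C[C@@H]2C=C([C@H](C)CCCO[Si](c3ccccc3)(c3ccccc3)C(C)(C)C)[C@](C)(O)C[C@@H]2O1 | intermediate
26 | 3-[(dimethylamino)methyl] derivative of 25 (Mannich base, C3 epimers) | CN(C)CC1C(=O)O[C@H]2C[C@@](C)(O)C([C@H](C)CCCO[Si](c3ccccc3)(c3ccccc3)C(C)(C)C)=C[C@H]21 | intermediate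
27 | methiodide of 26 | C[N+](C)(C)CC1C(=O)O[C@H]2C[C@@](C)(O)C([C@H](C)CCCO[Si](c3ccccc3)(c3ccccc3)C(C)(C)C)=C[C@H]21.[I-] | intermediate
28 | (3aS,6R,7aS)-5-[(R)-5-(tert-butyldiphenylsilyloxy)pentan-2-yl]-6-hydroxy-6-methyl-3-methylene-3a,6,7,7a-tetrahydrobenzofuran-2(3H)-one | C=C1C(=O)O[C@H]2C[C@@](C)(O)C([C@H](C)CCCO[Si](c3ccccc3)(c3ccccc3)C(C)(C)C)=C[C@H]21 | intermediate
29 | (3S,3aS,6R,7aS)-3-(hydroxymethyl)-3-(iodomethyl) lactone from 28 | OC[C@]1(CI)C(=O)O[C@H]2C[C@@](C)(O)C([C@H](C)CCCO[Si](c3ccccc3)(c3ccccc3)C(C)(C)C)=C[C@H]21 | intermediate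
30 | 3-formyl-3-(iodomethyl) lactone | O=C[C@]1(CI)C(=O)O[C@H]2C[C@@](C)(O)C([C@H](C)CCCO[Si](c3ccccc3)(c3ccccc3)C(C)(C)C)=C[C@H]21 | intermediate
31 | fragment 2: 3-(iodomethyl)-3-[(Z)-2-iodoprop-1-enyl] lactone | I/C(C)=C\[C@]1(CI)C(=O)O[C@H]2C[C@@](C)(O)C([C@H](C)CCCO[Si](c3ccccc3)(c3ccccc3)C(C)(C)C)=C[C@H]21 | intermediate
32 | cascade precursor (C4–C5 linked trienoate, neopentyl iodide) | C1C(=O)O[C@@H]2C[C@@H](C)C(=CC(=O)OC(C)(C)C)C(/C(C)=C\[C@]5(CI)C(=O)O[C@H]6C[C@@](C)(O)C([C@H](C)CCCO[Si](c7ccccc7)(c7ccccc7)C(C)(C)C)=C[C@H]65)=C[C@@H]12 | intermediate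
33 | primary C13′ radical from 32 | C1C(=O)O[C@@H]2C[C@@H](C)C(=CC(=O)OC(C)(C)C)C(/C(C)=C\[C@]5([CH2])C(=O)O[C@H]6C[C@@](C)(O)C([C@H](C)CCCO[Si](c7ccccc7)(c7ccccc7)C(C)(C)C)=C[C@H]65)=C[C@@H]12 | intermediate
34 | α-ester C2 radical after the 6-exo closure | C1C(=O)O[C@@H]2C[C@@H](C)[C@@]3(C[C@]5(C(=O)O[C@H]6C[C@@](C)(O)C([C@H](C)CCCO[Si](c7ccccc7)(c7ccccc7)C(C)(C)C)=C[C@H]65)C=C(C)C3=C[C@@H]12)[CH]C(=O)OC(C)(C)C | intermediate
35 | C4–C5–C6 allyl radical after the 5-exo closure | C1C(=O)O[C@@H]2C[C@@H](C)[C@]34C[C@]5(C(=O)O[C@H]6C[C@@](C)(O)C([C@H](C)CCCO[Si](c7ccccc7)(c7ccccc7)C(C)(C)C)=C[C@H]65)[C@H](C(C)=C3[CH][C@@H]12)C4C(=O)OC(C)(C)C | intermediate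
36 | pentacyclic tert-butyl ester (C2 epimers) | C1C(=O)O[C@@H]2C[C@@H](C)[C@]34C[C@]5(C(=O)O[C@H]6C[C@@](C)(O)C([C@H](C)CCCO[Si](c7ccccc7)(c7ccccc7)C(C)(C)C)=C[C@H]65)[C@H](C(C)=C3C[C@@H]12)C4C(=O)OC(C)(C)C | intermediate
37 | C11 Mannich base of 36 | CN(C)CC1C(=O)O[C@@H]2C[C@@H](C)[C@]34C[C@]5(C(=O)O[C@H]6C[C@@](C)(O)C([C@H](C)CCCO[Si](c7ccccc7)(c7ccccc7)C(C)(C)C)=C[C@H]65)[C@H](C(C)=C3C[C@@H]12)C4C(=O)OC(C)(C)C | intermediate
38 | methiodide of 37 | C[N+](C)(C)CC1C(=O)O[C@@H]2C[C@@H](C)[C@]34C[C@]5(C(=O)O[C@H]6C[C@@](C)(O)C([C@H](C)CCCO[Si](c7ccccc7)(c7ccccc7)C(C)(C)C)=C[C@H]65)[C@H](C(C)=C3C[C@@H]12)C4C(=O)OC(C)(C)C.[I-] | intermediate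
39 | pentacyclic tert-butyl ester with C11=C13 methylene lactone | C=C1C(=O)O[C@@H]2C[C@@H](C)[C@]34C[C@]5(C(=O)O[C@H]6C[C@@](C)(O)C([C@H](C)CCCO[Si](c7ccccc7)(c7ccccc7)C(C)(C)C)=C[C@H]65)[C@H](C(C)=C3C[C@@H]12)C4C(=O)OC(C)(C)C | intermediate
40 | trimethylsilyl ester and C10′ trimethylsilyl ether from 39 | C=C1C(=O)O[C@@H]2C[C@@H](C)[C@]34C[C@]5(C(=O)O[C@H]6C[C@@](C)(O[Si](C)(C)C)C([C@H](C)CCCO[Si](c7ccccc7)(c7ccccc7)C(C)(C)C)=C[C@H]65)[C@H](C(C)=C3C[C@@H]12)C4C(=O)O[Si](C)(C)C | intermediate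
41 | C2 carboxylic acid with C10′ trimethylsilyl ether | C=C1C(=O)O[C@@H]2C[C@@H](C)[C@]34C[C@]5(C(=O)O[C@H]6C[C@@](C)(O[Si](C)(C)C)C([C@H](C)CCCO[Si](c7ccccc7)(c7ccccc7)C(C)(C)C)=C[C@H]65)[C@H](C(C)=C3C[C@@H]12)C4C(=O)O | intermediate
42 | C2 (R)-acetate with C10′ trimethylsilyl ether and C1′ silyl ether | C=C1C(=O)O[C@@H]2C[C@@H](C)[C@]34C[C@]5(C(=O)O[C@H]6C[C@@](C)(O[Si](C)(C)C)C([C@H](C)CCCO[Si](c7ccccc7)(c7ccccc7)C(C)(C)C)=C[C@H]65)[C@H](C(C)=C3C[C@@H]12)[C@H]4OC(C)=O | intermediate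
43 | C1′,C10′-diol C2-acetate | C=C1C(=O)O[C@@H]2C[C@@H](C)[C@]34C[C@]5(C(=O)O[C@H]6C[C@@](C)(O)C([C@H](C)CCCO)=C[C@H]65)[C@H](C(C)=C3C[C@@H]12)[C@H]4OC(C)=O | intermediate
44 | CNP0257312.1 | C=C1C(=O)O[C@@H]2C[C@@H](C)[C@]34C[C@]5(C(=O)O[C@H]6C[C@@](C)(O)C([C@H](C)CCCOC(C)=O)=C[C@H]65)[C@H](C(C)=C3C[C@@H]12)[C@H]4OC(C)=O | target

**Count and risks**

Total step count: 30. Longest linear sequence: 18 steps (steps 1–11, then 24–30).

Steps most likely to fail:

Step 25. Hydrogen transfer to the α-ester radical may outrun the transannular closure, or hydrogen may be delivered to the tertiary end of the allyl radical. Fallback, setting out from 11 and 31 and returning at 36: the two ring closures are separated and the second is made a two-electron event. Knoevenagel condensation of 11 with tert-butyl methyl malonate (TiCl4, pyridine, THF) would give the alkylidene malonate F1. Miyaura borylation would give the boronate F2, and Suzuki coupling with 31 the malonate triene F3. Tin hydride cyclisation onto the doubly activated acceptor should stop at the monocyclic malonate F4, since the malonyl radical is reduced faster than it cyclises. Palladium-catalysed intramolecular hydroalkylation of the 1,3-diene (Pd(OAc)2, 1,3-bis(diphenylphosphino)propane, Et3N, toluene) would then add hydrogen to C6 and the malonate carbon to C3 of the allyl complex, giving the bicyclic malonate F5. Krapcho demethoxycarbonylation (LiCl, wet DMSO, 140 °C) comes back to 36.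

Step 21. The iodo-aldol may revert (loss of formaldehyde and iodide from the aluminium aldolate), or facial control at C11′ may be poor. Fallback, setting out from 28 and returning at 36: the halide is replaced by a selenolate, for which the organoaluminium Michael–aldol is established, and the carbon–selenium bond then serves as the radical precursor. Me2AlSePh followed by formaldehyde would give the selenide alcohol F6. Dess–Martin oxidation would give the aldehyde F7, and the iodo-ylide olefination of step 23 the (Z)-vinyl iodide F8. Suzuki coupling with 13 would give the selenide cascade precursor F9, which under the conditions of step 25 should enter the same cascade and reach 36.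

Step 18. Configuration at C4′ may erode during the lithium–zinc exchange, and coupling at the hindered α-bromoenone may be slow. Fallback, setting out from 17 and returning at 25: the stereocentre is created after the carbon–carbon bond. Suzuki coupling of 17 with 2-[5-(tert-butyldiphenylsilyloxy)pent-1-en-2-yl]-4,4,5,5-tetramethyl-1,3,2-dioxaborolane (PdCl2(dppf), K3PO4) would give the dienone F10. Methylcerium addition as in step 19 would give the dienol F11. Hydroxyl-directed hydrogenation of the 1,1-disubstituted alkene with [Ir(cod)(PCy3)(py)]PF6 and H2, delivered from the face of the tertiary carbinol, should set C4′ and come back to 25.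

Further compounds
F1 | step 25 | tert-butyl methyl 2-[(3aR,7R,8aR)-5-iodo-7-methyl-2-oxo-3,3a,8,8a-tetrahydro-2H-cyclohepta[b]furan-6(7H)-ylidene]malonate | C1C(=O)O[C@@H]2C[C@@H](C)C(=C(C(=O)OC)C(=O)OC(C)(C)C)C(I)=C[C@@H]12
F2 | step 25 | 5-(pinacolboryl) analogue of F1 | C1C(=O)O[C@@H]2C[C@@H](C)C(=C(C(=O)OC)C(=O)OC(C)(C)C)C(B3OC(C)(C)C(C)(C)O3)=C[C@@H]12
F3 | step 25 | malonate analogue of cascade precursor 32 | C1C(=O)O[C@@H]2C[C@@H](C)C(=C(C(=O)OC)C(=O)OC(C)(C)C)C(/C(C)=C\[C@]5(CI)C(=O)O[C@H]6C[C@@](C)(O)C([C@H](C)CCCO[Si](c7ccccc7)(c7ccccc7)C(C)(C)C)=C[C@H]65)=C[C@@H]12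
F4 | step 25 | monocyclic malonate (C1–C13′ bond formed, diene intact) | C1C(=O)O[C@@H]2C[C@@H](C)[C@@]3(C[C@]5(C(=O)O[C@H]6C[C@@](C)(O)C([C@H](C)CCCO[Si](c7ccccc7)(c7ccccc7)C(C)(C)C)=C[C@H]65)C=C(C)C3=C[C@@H]12)C(C(=O)OC)C(=O)OC(C)(C)C
F5 | step 25 | bicyclic malonate (C2–C3 bond formed, C4=C5) | C1C(=O)O[C@@H]2C[C@@H](C)[C@]34C[C@]5(C(=O)O[C@H]6C[C@@](C)(O)C([C@H](C)CCCO[Si](c7ccccc7)(c7ccccc7)C(C)(C)C)=C[C@H]65)[C@H](C(C)=C3C[C@@H]12)C4(C(=O)OC)C(=O)OC(C)(C)C
F6 | step 21 | 3-(hydroxymethyl)-3-[(phenylselanyl)methyl] lactone | OC[C@]1(C[Se]c4ccccc4)C(=O)O[C@H]2C[C@@](C)(O)C([C@H](C)CCCO[Si](c3ccccc3)(c3ccccc3)C(C)(C)C)=C[C@H]21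
F7 | step 21 | 3-formyl-3-[(phenylselanyl)methyl] lactone | O=C[C@]1(C[Se]c4ccccc4)C(=O)O[C@H]2C[C@@](C)(O)C([C@H](C)CCCO[Si](c3ccccc3)(c3ccccc3)C(C)(C)C)=C[C@H]21
F8 | step 21 | 3-[(Z)-2-iodoprop-1-enyl]-3-[(phenylselanyl)methyl] lactone | I/C(C)=C\[C@]1(C[Se]c4ccccc4)C(=O)O[C@H]2C[C@@](C)(O)C([C@H](C)CCCO[Si](c3ccccc3)(c3ccccc3)C(C)(C)C)=C[C@H]21
F9 | step 21 | selenide analogue of cascade precursor 32 | C1C(=O)O[C@@H]2C[C@@H](C)C(=CC(=O)OC(C)(C)C)C(/C(C)=C\[C@]5(C[Se]c8ccccc8)C(=O)O[C@H]6C[C@@](C)(O)C([C@H](C)CCCO[Si](c7ccccc7)(c7ccccc7)C(C)(C)C)=C[C@H]65)=C[C@@H]12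
F10 | step 18 | (3aR,7aS)-5-[5-(tert-butyldiphenylsilyloxy)pent-1-en-2-yl]-3a,7a-dihydrobenzofuran-2,6(3H,7H)-dione | O=C1C[C@@H]2C=C(C(=C)CCCO[Si](c3ccccc3)(c3ccccc3)C(C)(C)C)C(=O)C[C@@H]2O1
F11 | step 18 | (3aR,6R,7aS)-5-[5-(tert-butyldiphenylsilyloxy)pent-1-en-2-yl]-6-hydroxy-6-methyl-3a,6,7,7a-tetrahydrobenzofuran-2(3H)-one | O=C1C[C@@H]2C=C(C(=C)CCCO[Si](c3ccccc3)(c3ccccc3)C(C)(C)C)[C@](C)(O)C[C@@H]2O1
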